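| setting | autumn | dusk | winter |
|---|---|---|---|
| substrate | 0.050 M | 0.050 M | 0.050 M |
| coupling partner | 0.0550 M | 0.0550 M | 0.0550 M |
| temperature | 60 °C | 35 °C | 10 °C |
| time | 40 s | 40 s | 40 s |

    crystals ⇌ by-product, rate k1*(cs1 - [by-product]) while solid is left; crystals form when [by-product] > cs1 (cs1 = 1.6 mM, k1 = 0.228 s⁻¹)
    substrate + target → side product (k2 = 0.716 M⁻¹ s⁻¹, Ea2 = 46.0 kJ mol⁻¹)
    substrate + coupling partner ⇌ target + by-product (K3 = 1.68, k3 = 0.408 M⁻¹ s⁻¹, Ea3 = 41.0 kJ mol⁻¹, ΔH3 = −25.0 kJ mol⁻¹)
    (constants at 35 °C)

- in percentages every species weighs as the substrate in it: one side product counts as two
- for by-product the crystals are counted in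
- as a solid, counted per litre of solution: crystals
- at 35 °C the constants are as listed, elsewhere as the activation energies and enthalpies make them

- the flask that comes out highest in amount of target, in percent of the substrate charged, or "all alike" when all lie within 1.5 percentage points (autumn / dusk / winter / all alike)
- target at the end, in percent of the substrate charged, autumn
- target at the end, in percent of the substrate charged, dusk
- target at the end, in percent of the substrate charged, winter

In each flask 0.050 M of substrate meets 0.0550 M of coupling partner, but every target lost to the side step takes a second substrate with it, so making and losing target draw on one pot. If I set the reverse step aside as an assumption and equate making with loss, c(substrate) cancels, and target stops rising where c(target) equals c(coupling partner)/r. Here r, the selectivity factor, is the side step's constant over the coupling step's, 1.75 at dusk. Following target against the falling coupling partner gives the ceiling, the peak c(target) = c(coupling partner at the start)·r^(−r/(r−1)), which at dusk is 29.8 % of the substrate charged. Since r moves with the activation energies' difference of 5.00 kJ mol⁻¹ as the equilibrium constant moves with the enthalpy, r is 1.48 in winter and 2.03 in autumn, which puts the ceilings at 32.9 % and 27.2 %.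

Two colleagues read these numbers differently. The ceiling side says winter must win, for its ceiling is the highest and its equilibrium constant of 3.98 exceeds autumn's 0.808. The clock side answers that the ceilings span 5.7 percentage points while the coupling step's speed spans a factor of 14. It counts lifetimes of substrate in 40 s, holding c(coupling partner) at its starting value as a simplification, the coupling constant times that concentration times the time: 0.219 in winter, 0.898 at dusk, 2.98 in autumn. On that count the coupling step in winter turns over about 19.6 % of the substrate, which lies below the winter ceiling.

My own reckoning, with the reverse step set aside, goes this far: winter under 19.6 %, autumn under 27.2 %, dusk under 29.8 %. It gives no number for dusk, though I side with the clock and pick dusk. The forecast, the clock side's number, gives 25.3 % for autumn, 28.2 % for dusk and 15.5 % for winter, picks dusk, and says “dusk ends near the maximum”; each value lies under my figure for its flask.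

The simulation gives 23.5 % for autumn, 27.8 % for dusk and 15.7 % for winter, so dusk is highest and the clock side wins. The ceiling side's ground comes at 400 s, where winter leads with 32.6 % against its ceiling of 32.9 %, dusk holding 25.5 % and autumn 11.5 %. Winter with 0.22 M of coupling partner reckons the same way: its ceiling rises to 132 % of the substrate charged, above the charge, and its clock to 0.874 lifetimes, a turnover by the coupling step of 58.3 %. That flask ends with 40.8 % of its substrate left and 49.1 % as target.

The constants were chosen freely; the run is a simulation.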